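Numbering used throughout: C1 bears the 4-oxyphenyl ring, C2 the 3,5-dioxyphenyl ring, C3 the side chain whose first carbon is Cα; C3a and C7a are the fusion carbons next to C3 and C1; the ring oxygens are on C5 and C7. This numbering is kept for every compound, also where nomenclature rules would reverse it.

## The problem

The target 23 is an indane: a cyclopentane fused to a resorcinol-type benzene ring, with three different substituents on the adjacent sp3 carbons C1, C2 and C3, all trans, and a fourth stereocentre, Cα, outside the ring. Only the five-membered ring has to be built, so the task is one ring closure and four stereocentres, (1R,2S,3R,αR), in absolute sense. C2 is the centre that can steer the others: a nucleophile enters at C1 anti to the C2 aryl group, and C3 trans to C2 is the stable arrangement, restored by enolisation whenever C3 is α to a carbonyl group. Cα has only C3 as a neighbour and needs a chiral reagent, and the absolute configuration of the ring must be imposed from outside because no chiral building block fits. The Cα carbinol is a 4-hydroxybenzylic alcohol that ionises to a p-quinone methide under acid or Lewis acid, so it cannot be present when aryl ethers are cleaved. C1 is benzylic and ortho/para to two ring oxygens, so a leaving group there ionises just as easily, with loss of the C2 hydrogen to a 2-arylindene as the escape; the three resorcinol-type rings are strong π-nucleophiles towards any cation and, once free, are easily oxidised. The two fusion carbons differ: C7a is ortho to O7 and para to O5, whereas C3a is meta to both, so the C3–C3a bond cannot be made by electrophilic substitution but C3a is well suited to carry a carbon–metal bond; with C1 as a formyl group on C7a, such an arylmetal offers a nucleophilic C3a and an electrophilic C1 to the two ends of a C2=C3 alkene.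

## Retrosynthesis

**Cα–H and the phenol masks (23 ⇐ 22 ⇐ 21 ⇐ 20 ⇐ 19).** The last bond made is the Cα–H bond, by reagent-controlled reduction of an aryl ketone. The carbinol cannot survive demethylation, so the six methyl ethers of ketone 19 are cleaved first to give hexaphenol 20. The phenols are then masked as acetates (21), because free phenols would consume borane and deactivate the ketone. Reduction gives carbinol 22, and cold base-catalysed methanolysis releases 23. Setting Cα earlier would leave no way to remove the methyl ethers. The forward steps need face selection at a ketone flanked by two bulky groups and a deacetylation that leaves the carbinol untouched.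

**Cα–aryl bond (19 ⇐ 18 ⇐ 16 + 17; 16 ⇐ 15 ⇐ 14).** Cutting the bond between Cα and its aryl ring removes a whole ring and leaves a one-carbon handle on C3. Ketone 19 comes from carbinol 18 by oxidation, and 18 from aldehyde 16 and Grignard reagent 17. Aldehyde 16 comes from alcohol 15 and its silyl ether 14. Cutting C3–Cα instead would require a C3 nucleophile or electrophile on the finished ring and would put the C3 configuration at risk. The one-carbon handle as an inert CH2OSi group is also exactly what an alkene partner can carry through the ring-forming step. The Cα configuration of 18 does not matter, and C3 is protected by the thermodynamic preference for trans.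

**C1–aryl bond (14 ⇐ 13 ⇐ 10 + 11; 10 ⇐ 9).** C1 is the natural electrophilic carbon, so its aryl group is added last to the ring, which lets the ring-forming step end in a plain carbinol. A free C1 cation trapped by a simple aryl ether was set aside: the dimethoxyphenyl rings of the substrate are far better π-nucleophiles than such a trap and would compete, and ortho attack would add isomers. Instead the aryl group is delivered from boron: the peri phenol O7–H and the C1 carbinol of diol 10 condense with boronic acid 11, water is lost to give o-quinone methide 12, and the aryl group moves from the oxygen-bound boron to C1 anti to the C2 aryl group, giving 13. This needs O7 to be distinguishable from the other ether oxygens. It is therefore carried as a benzyl ether in 9, removed by neutral hydrogenolysis (acid would ionise C1–OH), and the phenol of 13 is methylated to 14 so that the later oxidations meet no free phenol. The forward step must transfer the aryl group faster than the quinone methide tautomerises to the indene.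

**The ring (9 ⇐ 4 + 8), key disconnection.** The C3–C3a and C1–C2 bonds are cut together. Friedel–Crafts closures can only bond the C7a side of the arene and require the stereocentres to be made beforehand. The metal-mediated cut is the one that makes the ring and both C2 and C3 from two achiral partners with a chiral catalyst: arylboronate 4 (C3a–B, C1 as ortho formyl) and (E)-cinnamyl silyl ether 8 (C2=C3). The precursors are a trisubstituted benzaldehyde and a cinnamyl ether. The forward reaction must insert the alkene with the aryl group going to C3, add the C2–Rh bond to the aldehyde before β-hydride elimination, and select one alkene face.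

**The partners (4 ⇐ 3 ⇐ 2 ⇐ 1; 8 ⇐ 7 ⇐ 5).** Boronate 4 comes from bromide 3 by C–B for C–Br exchange. Benzyl ether 3 comes from phenol 2, and 2 from commercial dimethoxy aldehyde 1 by chelation-directed cleavage of the one methyl ether next to the formyl group. Silyl ether 8 comes from allylic alcohol 7, made from commercial cinnamic acid 5 through mixed anhydride 6.

## Roads not taken

**Alternative 1:** The cut is the C1–C7a bond, with the reactivity stored in a cyclopropane. In the donor–acceptor cyclopropane A1, [1,2-bis(3,5-dimethoxyphenyl)-3-(4-methoxyphenyl)cyclopropyl](4-methoxyphenyl)methanone, Sc(OTf)3 on the ketone would break the ring bond between the anisyl-bearing carbon (C1) and the acyl-bearing carbon (C3). The dimethoxyphenyl ring on C3 would then close onto the C1 cation through its ortho carbon (C7a), and protonation of the enolate would give the all-trans ketone A2.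
- Merits: A2 is the same compound as 19, so one ring-forming step reaches the point the chosen plan reaches at step 13. The C1 aryl group is already in place, the Friedel–Crafts closure is electronically matched, and all-trans is the stable outcome.
- Weak points: the difficulty moves into A1, a cyclopropane with an aryl/aroyl quaternary carbon and two aryl methines. It would have to come from transfer of a hindered acyl carbene to a trans-stilbene, a poorly precedented pairing. C1 and C3 are planar in the opened zwitterion, so only C2 carries the absolute configuration, and it would have to be set in that cyclopropanation. C2–H also sits next to the cation, where its loss would erase the centre.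
- Comparison: in step count and in arriving directly at 19 this road is better. The chosen plan sets against it that both ring stereocentres come from a catalyst acting on two simple achiral partners, and that its single unknown step has a fallback in known chemistry.

**Alternative 2:** The cut is at C1 twice, the C1–C7a and C1–aryl bonds. The aldehyde ester A3, methyl 2,3-bis(3,5-dimethoxyphenyl)-4-oxobutanoate, would cyclise in CF3SO3H/hexafluoroisopropanol by attack of the C3 aryl ring (through C7a) on the protonated aldehyde. The indanol would ionise, and the para carbon of phenol would capture the C1 cation anti to the C2 aryl group, giving the all-trans ester A4, methyl 2-(3,5-dimethoxyphenyl)-1-(4-hydroxyphenyl)-5,7-dimethoxyindane-3-carboxylate.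
- Merits: two C–C bonds at C1 in one flask, no transition metal, no O7 protecting-group exchange, and a precursor with two identical aryl groups.
- Weak points: both stereocentres of A3 are enolisable (α to aldehyde and α to ester), so configuration set before the superacid step can leak, and making A3 as one enantiomer is an unsolved problem in itself. The C1 cation can lose C2–H to the 2-arylindene. Phenol is a weaker π-nucleophile than the dimethoxyphenyl rings of a second substrate molecule, and it can also react at its ortho carbon or at oxygen. The ester of A4 must still be converted to the aryl ketone with a free phenol present.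
- Comparison: this road is shorter to a C1-arylated indane and simpler in reagents. The chosen plan offers catalyst-set absolute configuration and a C1 arylation by aryl transfer within a boron complex, which avoids a free cation in strong acid.

**Alternative 3:** The cut is the C3–C3a bond, made by a 1,2-shift. Photolysis of the diazo ketone A5, 2-diazo-3-(3,5-dimethoxyphenyl)-5,7-dimethoxy-4-(4-methoxyphenyl)-3,4-dihydronaphthalen-1(2H)-one, in methanol would expel N2. The aryl carbon would migrate from the carbonyl carbon to the carbene carbon (Wolff rearrangement), contracting the six-membered ring, and methanol would add to the ketene to give the ester A6, methyl 2-(3,5-dimethoxyphenyl)-5,7-dimethoxy-1-(4-methoxyphenyl)indane-3-carboxylate. The centre α to the ester settles as all-trans.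
- Merits: the ring contraction is a known reaction of 2-diazo-1-tetralones, the two aryl-bearing centres are untouched by it, and all oxygens stay as robust methyl ethers. In precedent for the key step this road is safer than the chosen one.
- Weak points: the real work becomes A5: an enantiopure trans-3,4-diaryl tetralone with the 5,7-dioxygen pattern, then diazo transfer next to a hindered methine. The carbene has a hydrogen on the adjacent carbon (1,2-hydride shift to an enone) and four electron-rich rings (insertion or ring expansion) as competitors. A6 still needs conversion of the ester to the aryl ketone.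
- Comparison: the chosen plan is shorter to the ring and makes ring and stereocentres in one catalytic step, at the price of an unprecedented substrate class in that step.

Key step: step 6

Remarks on the chemistry (assumptions):
- The chiral diene is Ph-bod*, 2,5-diphenylbicyclo[2.2.2]octa-2,5-diene. Its sense of induction on this new substrate class cannot be predicted with confidence; the ligand enantiomer that favours the ring as drawn is chosen by trial.
- Grignard reagent 17 is taken as the commercial THF solution.

## Route

Step 1
Reactants: 1 2-bromo-4,6-dimethoxybenzaldehyde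
Product: 2 2-bromo-6-hydroxy-4-methoxybenzaldehyde
Conditions: BCl3 (1.5 equiv), CH2Cl2, −78 → 0 °C; aq. work-up
Reagents that add atoms: none
Why: Chelation-directed Lewis-acid ether cleavage: BCl3 bridges the formyl oxygen and the neighbouring methoxy oxygen in a six-membered chelate, so only the ortho methyl ether is cut; the para ether and the bromide stay.

Step 2
Reactants: 2 2-bromo-6-hydroxy-4-methoxybenzaldehyde
Product: 3 2-(benzyloxy)-6-bromo-4-methoxybenzaldehyde
Conditions: BnBr, K2CO3, DMF, rt
Reagents that add atoms: benzyl bromide, BrCc1ccccc1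
Why: Williamson ether synthesis on an acidic salicylaldehyde-type phenol; benzyl is chosen because it withstands palladium/acetate and aqueous KOH and is later removed without acid.

Step 3
Reactants: 3 2-(benzyloxy)-6-bromo-4-methoxybenzaldehyde
Product: 4 2-(benzyloxy)-4-methoxy-6-(4,4,5,5-tetramethyl-1,3,2-dioxaborolan-2-yl)benzaldehyde
Conditions: B2pin2, PdCl2(dppf) (3 mol%), KOAc, 1,4-dioxane, 85 °C
Reagents that add atoms: bis(pinacolato)diboron, CC1(C)OB(OC1(C)C)B1OC(C)(C)C(C)(C)O1
Why: Miyaura borylation of an aryl bromide; the weak acetate base suppresses Suzuki homocoupling and the aldehyde is tolerated.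

Step 4
Reactants: 5 (E)-3-(3,5-dimethoxyphenyl)prop-2-enoic acid
Product: 7 (E)-3-(3,5-dimethoxyphenyl)prop-2-en-1-ol, via mixed carbonic anhydride 6 (not isolated)
Conditions: ClCO2Et, Et3N, THF, −10 °C; then NaBH4, H2O, 0 °C → rt
Reagents that add atoms: ethyl chloroformate, CCOC(=O)Cl (its atoms are held by intermediate 6 only)
Why: Mixed-anhydride activation followed by borohydride reduction takes the acid to the allylic alcohol without 1,4-reduction, so the (E)-alkene is kept.

Step 5
Reactants: 7 (E)-3-(3,5-dimethoxyphenyl)prop-2-en-1-ol
Product: 8 (E)-tert-butyl{[3-(3,5-dimethoxyphenyl)prop-2-en-1-yl]oxy}dimethylsilane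
Conditions: TBSCl, imidazole, DMF, rt
Reagents that add atoms: tert-butyldimethylsilyl chloride, CC(C)(C)[Si](C)(C)Cl
Why: Imidazole-promoted silylation; the silyl ether stops rhodium-mediated isomerisation of the allylic alcohol and is too poor a leaving group for β-oxygen elimination.

Step 6
Reactants: 4 2-(benzyloxy)-4-methoxy-6-(4,4,5,5-tetramethyl-1,3,2-dioxaborolan-2-yl)benzaldehyde; 8 (E)-tert-butyl{[3-(3,5-dimethoxyphenyl)prop-2-en-1-yl]oxy}dimethylsilane
Product: 9 (2S,3R)-7-(benzyloxy)-3-{[(tert-butyldimethylsilyl)oxy]methyl}-2-(3,5-dimethoxyphenyl)-5-methoxyindan-1-ol (2,3-trans; both C1 epimers are used)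
Conditions: [RhCl(C2H4)2]2 (2.5 mol%), Ph-bod* (5.5 mol%; the enantiomer that leads to the 2S,3R series), KOH (0.5 equiv, aq.), 1,4-dioxane/H2O 10:1, 60 °C; 4 in excess (1.5 equiv)
Reagents that add atoms: none
Why: Proposed new method: the hydroxorhodium–diene complex formed from the chloride dimer and KOH should transmetalate with 4 to an arylrhodium at C3a, which inserts the (E)-alkene of 8 with the aryl group going to the CH2OSi-bearing carbon (C3) and rhodium to C2, held there as an η3-benzyl complex by the 3,5-dimethoxyphenyl ring; the C2–Rh bond then adds to the formyl group on the same arene and water protonates the rhodium alkoxide, returning Rh–OH. The closest known reaction type is the rhodium-catalysed [3+2] annulation of 2-formylarylboron reagents with alkynes, 1,3-dienes and strained alkenes, together with chiral-diene rhodium arylations of alkenes; an acyclic, unstrained styrenyl alkene has not served as the two-carbon partner. The cyclopentane ring closes by 5-exo-trig addition of the benzylic C2–Rh bond to the C1 carbonyl (C1–C2 bond) after the intermolecular C3–C3a bond. C3 is set by the chiral diene, which chooses the alkene face in the insertion; C2 follows from syn addition across the (E)-alkene and retention in the C–C bond formation, which puts the C2 aryl trans to the C3 CH2OSi group; C1 forms in the carbonyl addition without need for control because step 8 erases it. The step needs regioselective insertion (secured by benzylic stabilisation of rhodium at C2), carbonyl addition faster than β-hydride elimination of C3–H (helped by the formyl group within five-membered reach and by the diene, which leaves no free cis site in the benzyl complex) and face selectivity (ligand).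

Step 7
Reactants: 9 (2S,3R)-7-(benzyloxy)-3-{[(tert-butyldimethylsilyl)oxy]methyl}-2-(3,5-dimethoxyphenyl)-5-methoxyindan-1-ol
Product: 10 (2S,3R)-3-{[(tert-butyldimethylsilyl)oxy]methyl}-2-(3,5-dimethoxyphenyl)-5-methoxyindane-1,7-diol (both C1 epimers)
Conditions: H2 (1 atm), 10% Pd/C, EtOAc, rt; stopped at full conversion
Reagents that add atoms: none
Why: Catalytic hydrogenolysis of an aryl benzyl ether under neutral conditions, which is faster than cleavage of a benzylic alcohol; no acid is present to ionise C1–OH and the silyl ether is stable in ethyl acetate.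

Step 8
Reactants: 10 (2S,3R)-3-{[(tert-butyldimethylsilyl)oxy]methyl}-2-(3,5-dimethoxyphenyl)-5-methoxyindane-1,7-diol; 11 4-methoxyphenylboronic acid
Product: 13 (1R,2S,3R)-3-{[(tert-butyldimethylsilyl)oxy]methyl}-2-(3,5-dimethoxyphenyl)-5-methoxy-1-(4-methoxyphenyl)indan-7-ol, via o-quinone methide 12 (not isolated)
Conditions: 11 (2 equiv), (±)-3,3′-Br2-BINOL (15 mol%), 4 Å MS, toluene, 40 °C
Reagents that add atoms: none
Why: Biphenol-catalysed conjugate addition of an arylboron reagent to an o-quinone methide generated from an o-hydroxybenzyl alcohol: boron binds O7 and O1, water is lost at the doubly activated C1, and the aryl group moves from boron to C1. C1 is set by the substrate: the aryl group enters anti to the C2 aryl group, giving 1,2-trans, and both C1 epimers of 10 converge on the same planar intermediate.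

Step 9
Reactants: 13 (1R,2S,3R)-3-{[(tert-butyldimethylsilyl)oxy]methyl}-2-(3,5-dimethoxyphenyl)-5-methoxy-1-(4-methoxyphenyl)indan-7-ol
Product: 14 (1R,2S,3R)-3-{[(tert-butyldimethylsilyl)oxy]methyl}-2-(3,5-dimethoxyphenyl)-5,7-dimethoxy-1-(4-methoxyphenyl)indane
Conditions: MeI, K2CO3, DMF, 40 °C
Reagents that add atoms: iodomethane, CI
Why: Williamson methylation of the phenol; it removes the only free, oxidisable phenol before the two oxidations and the Grignard step and leaves six equal methyl ethers for one later cleavage.

Step 10
Reactants: 14 (1R,2S,3R)-3-{[(tert-butyldimethylsilyl)oxy]methyl}-2-(3,5-dimethoxyphenyl)-5,7-dimethoxy-1-(4-methoxyphenyl)indane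
Product: 15 [(1R,2S,3R)-2-(3,5-dimethoxyphenyl)-5,7-dimethoxy-1-(4-methoxyphenyl)indan-3-yl]methanol
Conditions: TBAF, THF, 0 °C → rt
Reagents that add atoms: none
Why: Fluoride-induced desilylation of a primary silyl ether; nothing else in the molecule responds to fluoride.

Step 11
Reactants: 15 [(1R,2S,3R)-2-(3,5-dimethoxyphenyl)-5,7-dimethoxy-1-(4-methoxyphenyl)indan-3-yl]methanol
Product: 16 (1R,2S,3R)-2-(3,5-dimethoxyphenyl)-5,7-dimethoxy-1-(4-methoxyphenyl)indane-3-carbaldehyde
Conditions: Dess–Martin periodinane, CH2Cl2, 0 °C → rt
Reagents that add atoms: none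
Why: Dess–Martin oxidation of a primary alcohol; C3 becomes enolisable but trans to the C2 aryl group is the stable arrangement, so enolisation cannot harm it.

Step 12
Reactants: 16 (1R,2S,3R)-2-(3,5-dimethoxyphenyl)-5,7-dimethoxy-1-(4-methoxyphenyl)indane-3-carbaldehyde; 17 4-methoxyphenylmagnesium bromide
Product: 18 [(1R,2S,3R)-2-(3,5-dimethoxyphenyl)-5,7-dimethoxy-1-(4-methoxyphenyl)indan-3-yl](4-methoxyphenyl)methanol (both Cα epimers)
Conditions: 17 (2 equiv), THF, −78 → 0 °C
Reagents that add atoms: none
Why: Grignard addition to an aldehyde at low temperature to outrun enolisation; the new Cα centre is not controlled and need not be, since step 13 removes it.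

Step 13
Reactants: 18 [(1R,2S,3R)-2-(3,5-dimethoxyphenyl)-5,7-dimethoxy-1-(4-methoxyphenyl)indan-3-yl](4-methoxyphenyl)methanol
Product: 19 [(1R,2S,3R)-2-(3,5-dimethoxyphenyl)-5,7-dimethoxy-1-(4-methoxyphenyl)indan-3-yl](4-methoxyphenyl)methanone
Conditions: Dess–Martin periodinane, CH2Cl2, rt
Reagents that add atoms: none
Why: Dess–Martin oxidation of a secondary benzylic alcohol merges both Cα epimers into one ketone; C3 stays trans for the thermodynamic reason given in step 11.

Step 14
Reactants: 19 [(1R,2S,3R)-2-(3,5-dimethoxyphenyl)-5,7-dimethoxy-1-(4-methoxyphenyl)indan-3-yl](4-methoxyphenyl)methanone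
Product: 20 [(1R,2S,3R)-2-(3,5-dihydroxyphenyl)-5,7-dihydroxy-1-(4-hydroxyphenyl)indan-3-yl](4-hydroxyphenyl)methanone
Conditions: BBr3 (12 equiv), CH2Cl2, −78 °C → rt; MeOH/H2O quench
Reagents that add atoms: none
Why: Lewis-acid cleavage of all six aryl methyl ethers, done at the ketone stage because a benzylic carbinol at Cα would ionise under BBr3; the deactivated aryl ketone and the ring C–H centres are inert.

Step 15
Reactants: 20 [(1R,2S,3R)-2-(3,5-dihydroxyphenyl)-5,7-dihydroxy-1-(4-hydroxyphenyl)indan-3-yl](4-hydroxyphenyl)methanone
Product: 21 the hexaacetate of 20: [(1R,2S,3R)-5,7-diacetoxy-2-(3,5-diacetoxyphenyl)-1-(4-acetoxyphenyl)indan-3-yl](4-acetoxyphenyl)methanone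
Conditions: Ac2O, pyridine, rt
Reagents that add atoms: acetic anhydride, CC(=O)OC(C)=O
Why: Acetylation of phenols; the acetates stop the phenols from consuming borane and raise the electrophilicity of the ketone, and they come off under mild base.

Step 16
Reactants: 21 [(1R,2S,3R)-5,7-diacetoxy-2-(3,5-diacetoxyphenyl)-1-(4-acetoxyphenyl)indan-3-yl](4-acetoxyphenyl)methanone
Product: 22 the hexaacetate of the target: (R)-[(1R,2S,3R)-5,7-diacetoxy-2-(3,5-diacetoxyphenyl)-1-(4-acetoxyphenyl)indan-3-yl](4-acetoxyphenyl)methanol
Conditions: Me-CBS (20 mol%, using the enantiomer that gives 22), BH3·SMe2 (0.7 equiv), THF, −20 °C; MeOH quench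
Reagents that add atoms: none
Why: Corey–Bakshi–Shibata reduction: with the aryl group as the large substituent the chosen oxazaborolidine enantiomer delivers hydride to the face that gives the (R)-carbinol; Cα is set by the reagent, and the ketone is reduced faster than aryl acetates at this temperature.

Step 17
Reactants: 22 (R)-[(1R,2S,3R)-5,7-diacetoxy-2-(3,5-diacetoxyphenyl)-1-(4-acetoxyphenyl)indan-3-yl](4-acetoxyphenyl)methanol
Product: 23 (1R,2S,3R)-2-(3,5-dihydroxyphenyl)-3-[(R)-hydroxy(4-hydroxyphenyl)methyl]-1-(4-hydroxyphenyl)indane-5,7-diol (CNP0214825.1)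
Conditions: K2CO3 (0.3 equiv), MeOH, 0 °C; neutralised with NH4Cl, no strong acid
Reagents that add atoms: none
Why: Base-catalysed transesterification (Zemplén-type methanolysis) of aryl acetates, fast at 0 °C; no bond to a stereocentre is touched, and cold, weakly basic conditions keep the 4-hydroxybenzylic carbinol from ionising.

## Compound list

1 | 2-bromo-4,6-dimethoxybenzaldehyde | COc1cc(Br)c(C=O)c(OC)c1 | starting material
2 | 2-bromo-6-hydroxy-4-methoxybenzaldehyde | COc1cc(O)c(C=O)c(Br)c1 | intermediate
3 | 2-(benzyloxy)-6-bromo-4-methoxybenzaldehyde | COc1cc(Br)c(C=O)c(OCc2ccccc2)c1 | intermediate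
4 | 2-(benzyloxy)-4-methoxy-6-(4,4,5,5-tetramethyl-1,3,2-dioxaborolan-2-yl)benzaldehyde | COc1cc(B2OC(C)(C)C(C)(C)O2)c(C=O)c(OCc2ccccc2)c1 | intermediate
5 | (E)-3-(3,5-dimethoxyphenyl)prop-2-enoic acid | COc1cc(/C=C/C(=O)O)cc(OC)c1 | starting material
6 | (E)-3-(3,5-dimethoxyphenyl)prop-2-enoic ethyl carbonic anhydride | CCOC(=O)OC(=O)/C=C/c1cc(OC)cc(OC)c1 | intermediate (not isolated)
7 | (E)-3-(3,5-dimethoxyphenyl)prop-2-en-1-ol | COc1cc(/C=C/CO)cc(OC)c1 | intermediate
8 | (E)-tert-butyl{[3-(3,5-dimethoxyphenyl)prop-2-en-1-yl]oxy}dimethylsilane | COc1cc(/C=C/CO[Si](C)(C)C(C)(C)C)cc(OC)c1 | intermediate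
9 | (2S,3R)-7-(benzyloxy)-3-{[(tert-butyldimethylsilyl)oxy]methyl}-2-(3,5-dimethoxyphenyl)-5-methoxyindan-1-ol, 2,3-trans, both C1 epimers | OC1c2c(OCc3ccccc3)cc(OC)cc2[C@H](CO[Si](C)(C)C(C)(C)C)[C@H]1c1cc(OC)cc(OC)c1 | intermediate
10 | (2S,3R)-3-{[(tert-butyldimethylsilyl)oxy]methyl}-2-(3,5-dimethoxyphenyl)-5-methoxyindane-1,7-diol, both C1 epimers | OC1c2c(O)cc(OC)cc2[C@H](CO[Si](C)(C)C(C)(C)C)[C@H]1c1cc(OC)cc(OC)c1 | intermediate
11 | 4-methoxyphenylboronic acid | COc1ccc(B(O)O)cc1 | starting material
12 | (2S,3R)-3-{[(tert-butyldimethylsilyl)oxy]methyl}-2-(3,5-dimethoxyphenyl)-5-methoxy-2,3-dihydro-7H-inden-7-one (o-quinone methide, C1=C7a) | O=C1C=C(OC)C=C2[C@H](CO[Si](C)(C)C(C)(C)C)[C@@H](c3cc(OC)cc(OC)c3)C=C12 | intermediate (not isolated)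
13 | (1R,2S,3R)-3-{[(tert-butyldimethylsilyl)oxy]methyl}-2-(3,5-dimethoxyphenyl)-5-methoxy-1-(4-methoxyphenyl)indan-7-ol | COc1ccc([C@@H]2c3c(O)cc(OC)cc3[C@H](CO[Si](C)(C)C(C)(C)C)[C@H]2c2cc(OC)cc(OC)c2)cc1 | intermediate
14 | (1R,2S,3R)-3-{[(tert-butyldimethylsilyl)oxy]methyl}-2-(3,5-dimethoxyphenyl)-5,7-dimethoxy-1-(4-methoxyphenyl)indane | COc1ccc([C@@H]2c3c(OC)cc(OC)cc3[C@H](CO[Si](C)(C)C(C)(C)C)[C@H]2c2cc(OC)cc(OC)c2)cc1 | intermediate
15 | [(1R,2S,3R)-2-(3,5-dimethoxyphenyl)-5,7-dimethoxy-1-(4-methoxyphenyl)indan-3-yl]methanol | COc1ccc([C@@H]2c3c(OC)cc(OC)cc3[C@H](CO)[C@H]2c2cc(OC)cc(OC)c2)cc1 | intermediate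
16 | (1R,2S,3R)-2-(3,5-dimethoxyphenyl)-5,7-dimethoxy-1-(4-methoxyphenyl)indane-3-carbaldehyde | COc1ccc([C@@H]2c3c(OC)cc(OC)cc3[C@H](C=O)[C@H]2c2cc(OC)cc(OC)c2)cc1 | intermediate
17 | 4-methoxyphenylmagnesium bromide | COc1ccc([Mg]Br)cc1 | starting material
18 | [(1R,2S,3R)-2-(3,5-dimethoxyphenyl)-5,7-dimethoxy-1-(4-methoxyphenyl)indan-3-yl](4-methoxyphenyl)methanol, both Cα epimers | COc1ccc([C@@H]2c3c(OC)cc(OC)cc3[C@H](C(O)c3ccc(OC)cc3)[C@H]2c2cc(OC)cc(OC)c2)cc1 | intermediate
19 | [(1R,2S,3R)-2-(3,5-dimethoxyphenyl)-5,7-dimethoxy-1-(4-methoxyphenyl)indan-3-yl](4-methoxyphenyl)methanone | COc1ccc([C@@H]2c3c(OC)cc(OC)cc3[C@H](C(=O)c3ccc(OC)cc3)[C@H]2c2cc(OC)cc(OC)c2)cc1 | intermediate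
20 | [(1R,2S,3R)-2-(3,5-dihydroxyphenyl)-5,7-dihydroxy-1-(4-hydroxyphenyl)indan-3-yl](4-hydroxyphenyl)methanone | Oc1ccc([C@@H]2c3c(O)cc(O)cc3[C@H](C(=O)c3ccc(O)cc3)[C@H]2c2cc(O)cc(O)c2)cc1 | intermediate
21 | [(1R,2S,3R)-5,7-diacetoxy-2-(3,5-diacetoxyphenyl)-1-(4-acetoxyphenyl)indan-3-yl](4-acetoxyphenyl)methanone | CC(=O)Oc1ccc([C@@H]2c3c(OC(C)=O)cc(OC(C)=O)cc3[C@H](C(=O)c3ccc(OC(C)=O)cc3)[C@H]2c2cc(OC(C)=O)cc(OC(C)=O)c2)cc1 | intermediate
22 | (R)-[(1R,2S,3R)-5,7-diacetoxy-2-(3,5-diacetoxyphenyl)-1-(4-acetoxyphenyl)indan-3-yl](4-acetoxyphenyl)methanol | CC(=O)Oc1ccc([C@@H]2c3c(OC(C)=O)cc(OC(C)=O)cc3[C@H]([C@@H](O)c3ccc(OC(C)=O)cc3)[C@H]2c2cc(OC(C)=O)cc(OC(C)=O)c2)cc1 | intermediate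
23 | (1R,2S,3R)-2-(3,5-dihydroxyphenyl)-3-[(R)-hydroxy(4-hydroxyphenyl)methyl]-1-(4-hydroxyphenyl)indane-5,7-diol | Oc1ccc([C@@H]2c3c(O)cc(O)cc3[C@H]([C@@H](O)c3ccc(O)cc3)[C@H]2c2cc(O)cc(O)c2)cc1 | target

## Step count and risk

Total: 17 steps. Longest linear sequence: 15 steps (1 → 2 → 3 → 4 → 9 → 10 → 13 → 14 → 15 → 16 → 18 → 19 → 20 → 21 → 22 → 23; steps 1–3 and 6–17). The side branch 5 → 7 → 8 is two steps.

Least certain steps:

**Step 6 (key step, proposed new method).** The most likely failure is β-hydride elimination of C3–H from the benzylrhodium intermediate, giving a Heck-type arylated alkene, or slow insertion of the unactivated 1,2-disubstituted alkene. In the second case, protodeboronation of 4 and addition of the arylrhodium to the aldehyde of another molecule would take over. Weak face selection is the second concern.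

The fallback uses known chemistry, sets out from 4 and returns at 9:
- Sonogashira coupling of commercial 1-bromo-3,5-dimethoxybenzene with commercial tert-butyldimethyl(prop-2-yn-1-yloxy)silane (PdCl2(PPh3)2, CuI, Et3N) gives the alkyne tert-butyl{[3-(3,5-dimethoxyphenyl)prop-2-yn-1-yl]oxy}dimethylsilane F1.
- The established rhodium-catalysed [3+2] annulation of a 2-formylarylboron reagent with an internal aryl alkyl alkyne ([Rh(OH)(cod)]2, dioxane/H2O) joins 4 and F1. The aryl group goes to the alkyl-bearing alkyne carbon, giving the racemic indenol 7-(benzyloxy)-3-{[(tert-butyldimethylsilyl)oxy]methyl}-2-(3,5-dimethoxyphenyl)-5-methoxy-1H-inden-1-ol F2.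
- An amine base (DABCO) shifts the C1 hydrogen to C3 and the enol tautomerises to the racemic trans ketone (2S*,3R*)-7-(benzyloxy)-3-{[(tert-butyldimethylsilyl)oxy]methyl}-2-(3,5-dimethoxyphenyl)-5-methoxyindan-1-one F3.
- Noyori–Ikariya transfer hydrogenation (RuCl(p-cymene)(TsDPEN), HCO2H/Et3N), run as a kinetic resolution with the catalyst enantiomer that consumes the (2S,3R) ketone, gives 9 as one C1 epimer and leaves the mirror-image ketone. The cost is half of the material.

**Step 8.** The most likely failure is tautomerisation of quinone methide 12 to the 2-arylindene (loss of C2–H, which erases C2), or self-condensation of 12, before the aryl group is transferred; incomplete anti delivery is a lesser concern. The fallback replaces the warm boron manifold by an anionic one at low temperature, sets out from 10 and returns at 13. Boc2O with iPr2NEt and catalytic DMAP converts the phenol of 10 to the carbonate (2S,3R)-7-[(tert-butoxycarbonyl)oxy]-3-{[(tert-butyldimethylsilyl)oxy]methyl}-2-(3,5-dimethoxyphenyl)-5-methoxyindan-1-ol F4. Grignard reagent 17 (3 equiv, THF, −78 °C → rt) deprotonates O1, the carbonate migrates to O1 and is expelled by the phenoxide to give 12 in the cold. A second equivalent of 17 adds to C1 anti to the C2 aryl group, giving 13 after work-up. This is the known generation of o-quinone methides from o-(tert-butoxycarbonyloxy)benzyl alcohols with organomagnesium reagents.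

**Step 7.** The most likely failure is over-reduction: once the phenol is free, the C1–O bond of the o-hydroxybenzyl alcohol can be hydrogenolysed on the metal surface. The fallback goes from 9 to 10 with no new compound. O1 is deprotonated (n-BuLi, THF, −78 °C) and the benzyl ether is cleaved by single-electron transfer from lithium 4,4′-di-tert-butylbiphenylide at −78 °C. In this manifold the alkoxide at C1 is not a leaving group and no catalyst surface is present.

**Step 16.** The most likely failure is poor face discrimination, because the ketone carries a bulky indanyl group as well as the aryl group; slow borane attack on the aryl acetates is a second concern. The fallback goes from 21 to 22 with no new compound. Noyori–Ikariya transfer hydrogenation with RuCl(p-cymene)[(R,R)-TsDPEN] in HCO2H/Et3N recognises the aryl group by an arene contact with the catalyst instead of by size, uses no borane, and has the (R)-carbinol as its usual outcome for aryl ketones.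

**Step 17.** The most likely failure is ionisation of the freed 4-hydroxybenzylic carbinol to a p-quinone methide during methanolysis or neutralisation, leading to epimerisation at Cα or to the Cα methyl ether. The fallback changes the phenol mask, sets out from 20 and returns at 23. TBSCl/imidazole gives the hexakis(silyl ether) [(1R,2S,3R)-5,7-bis(tert-butyldimethylsilyloxy)-2-[3,5-bis(tert-butyldimethylsilyloxy)phenyl]-1-[4-(tert-butyldimethylsilyloxy)phenyl]indan-3-yl][4-(tert-butyldimethylsilyloxy)phenyl]methanone F5. The same oxazaborolidine reduction gives the (R)-carbinol (R)-[(1R,2S,3R)-5,7-bis(tert-butyldimethylsilyloxy)-2-[3,5-bis(tert-butyldimethylsilyloxy)phenyl]-1-[4-(tert-butyldimethylsilyloxy)phenyl]indan-3-yl][4-(tert-butyldimethylsilyloxy)phenyl]methanol F6. Buffered fluoride (TBAF/AcOH, THF, 0 °C) then releases 23 without base and without a nucleophilic solvent.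

## Further compounds

F1 | step 6 | tert-butyl{[3-(3,5-dimethoxyphenyl)prop-2-yn-1-yl]oxy}dimethylsilane | COc1cc(C#CCO[Si](C)(C)C(C)(C)C)cc(OC)c1
F2 | step 6 | 7-(benzyloxy)-3-{[(tert-butyldimethylsilyl)oxy]methyl}-2-(3,5-dimethoxyphenyl)-5-methoxy-1H-inden-1-ol (racemic at C1) | OC1C(c2cc(OC)cc(OC)c2)=C(CO[Si](C)(C)C(C)(C)C)c2cc(OC)cc(OCc3ccccc3)c12
F3 | step 6 | (2S*,3R*)-7-(benzyloxy)-3-{[(tert-butyldimethylsilyl)oxy]methyl}-2-(3,5-dimethoxyphenyl)-5-methoxyindan-1-one (racemic trans; the (2S,3R) enantiomer is drawn) | O=C1c2c(OCc3ccccc3)cc(OC)cc2[C@H](CO[Si](C)(C)C(C)(C)C)[C@H]1c1cc(OC)cc(OC)c1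
F0 | step 7 | none | none
F4 | step 8 | (2S,3R)-7-[(tert-butoxycarbonyl)oxy]-3-{[(tert-butyldimethylsilyl)oxy]methyl}-2-(3,5-dimethoxyphenyl)-5-methoxyindan-1-ol (both C1 epimers) | OC1c2c(OC(=O)OC(C)(C)C)cc(OC)cc2[C@H](CO[Si](C)(C)C(C)(C)C)[C@H]1c1cc(OC)cc(OC)c1
F0 | step 16 | none | none
F5 | step 17 | [(1R,2S,3R)-5,7-bis(tert-butyldimethylsilyloxy)-2-[3,5-bis(tert-butyldimethylsilyloxy)phenyl]-1-[4-(tert-butyldimethylsilyloxy)phenyl]indan-3-yl][4-(tert-butyldimethylsilyloxy)phenyl]methanone | CC(C)(C)[Si](C)(C)Oc1ccc([C@@H]2c3c(O[Si](C)(C)C(C)(C)C)cc(O[Si](C)(C)C(C)(C)C)cc3[C@H](C(=O)c3ccc(O[Si](C)(C)C(C)(C)C)cc3)[C@H]2c2cc(O[Si](C)(C)C(C)(C)C)cc(O[Si](C)(C)C(C)(C)C)c2)cc1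
F6 | step 17 | (R)-[(1R,2S,3R)-5,7-bis(tert-butyldimethylsilyloxy)-2-[3,5-bis(tert-butyldimethylsilyloxy)phenyl]-1-[4-(tert-butyldimethylsilyloxy)phenyl]indan-3-yl][4-(tert-butyldimethylsilyloxy)phenyl]methanol | CC(C)(C)[Si](C)(C)Oc1ccc([C@@H]2c3c(O[Si](C)(C)C(C)(C)C)cc(O[Si](C)(C)C(C)(C)C)cc3[C@H]([C@@H](O)c3ccc(O[Si](C)(C)C(C)(C)C)cc3)[C@H]2c2cc(O[Si](C)(C)C(C)(C)C)cc(O[Si](C)(C)C(C)(C)C)c2)cc1
A1 | alternative 1 | [1,2-bis(3,5-dimethoxyphenyl)-3-(4-methoxyphenyl)cyclopropyl](4-methoxyphenyl)methanone, configured at the ring carbon that becomes C2 (the other two ring carbons lose their configuration in the ring opening) | COc1ccc(C(=O)C2(c3cc(OC)cc(OC)c3)[C@@H](c3cc(OC)cc(OC)c3)C2c2ccc(OC)cc2)cc1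
A2 | alternative 1 | all-trans [2-(3,5-dimethoxyphenyl)-5,7-dimethoxy-1-(4-methoxyphenyl)indan-3-yl](4-methoxyphenyl)methanone (identical with 19) | COc1ccc([C@@H]2c3c(OC)cc(OC)cc3[C@H](C(=O)c3ccc(OC)cc3)[C@H]2c2cc(OC)cc(OC)c2)cc1
A3 | alternative 2 | methyl 2,3-bis(3,5-dimethoxyphenyl)-4-oxobutanoate, with the configuration needed for the all-trans ring | COC(=O)[C@@H](c1cc(OC)cc(OC)c1)[C@H](C=O)c1cc(OC)cc(OC)c1
A4 | alternative 2 | all-trans methyl 2-(3,5-dimethoxyphenyl)-1-(4-hydroxyphenyl)-5,7-dimethoxyindane-3-carboxylate | Oc1ccc([C@@H]2c3c(OC)cc(OC)cc3[C@H](C(=O)OC)[C@H]2c2cc(OC)cc(OC)c2)cc1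
A5 | alternative 3 | trans-2-diazo-3-(3,5-dimethoxyphenyl)-5,7-dimethoxy-4-(4-methoxyphenyl)-3,4-dihydronaphthalen-1(2H)-one | COc1ccc([C@@H]2c3c(OC)cc(OC)cc3C(=O)C(=[N+]=[N-])[C@H]2c2cc(OC)cc(OC)c2)cc1
A6 | alternative 3 | all-trans methyl 2-(3,5-dimethoxyphenyl)-5,7-dimethoxy-1-(4-methoxyphenyl)indane-3-carboxylate | COc1ccc([C@@H]2c3c(OC)cc(OC)cc3[C@H](C(=O)OC)[C@H]2c2cc(OC)cc(OC)c2)cc1
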